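# Proposed total synthesis of torilin

## Retrosynthetic overview

1. Torilin ⇐ diol enone 18 (C8 angelate, then C11 acetate) ⇐ triol 14 by oxidation at C3 and acid-mediated shift of the C1=C5 double bond into the C4=C5 enone position, with C1 set by equilibration.
2. Triol 14 ⇐ tricyclic lactone 11: two equivalents of MeMgBr turn the lactone carbonyl into C11 and release the C3 hydroxyl; before that, the lactone bridge fixes C7 (protonation) and C8 (hydride addition).
3. Lactone 11 ⇐ diazo ester 9 by a tethered rhodium-carbenoid cyclopropanation/Cope [4+3] that forms C6–C7 and C9–C10. Enabling feature: the oxygenated arc C7–C8–C9 of the seven-membered ring faces the four-carbon arc C6–C5–C1–C10, whose inner atoms C5 and C1 are the fusion carbons of the five-membered ring (an s-cis-locked 1,2-bis(alkylidene)cyclopentane diene), and the C3 oxygen lies two ring atoms from C5, so the future C11 carboxyl can tie the carbenoid carbon C7 to C3–O.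
4. Diazo ester 9 ⇐ dienol 5 (diketene, diazo transfer, silylation) ⇐ enynol 4 by palladium-catalysed enyne cycloisomerisation ⇐ pent-3-ynal and a (Z)-crotylborane; this crotylation is the only external source of chirality, and C3/C4 are erased after they have relayed it.
5. Ring order: five-membered carbocycle (step 3), then the seven-membered carbocycle together with a temporary bridging lactone (step 6); the lactone is opened in step 8.

Key step: step 6

Remark: guaiane numbering is used for all intermediates (C1/C5 ring fusion, C3 carbonyl carbon, C4 methyl-bearing carbon, C6–C10 the rest of the seven-membered ring, C11 the side-chain carbinol carbon).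

Remark: the facial sense assumed for the diisopinocampheyl crotylborane in step 2 is the generally accepted one; it fixes the absolute configuration of the whole route.

## Route

Step 1
Reactants: 1 pent-3-yn-1-ol
Product: 2 pent-3-ynal
Conditions: Dess–Martin periodinane, NaHCO3, CH2Cl2, 0 to 23 °C; used at once as a cold solution
Reagents that add atoms: none
Why: Dess–Martin oxidation of a primary alcohol under buffered, non-basic conditions should give the β,γ-alkynyl aldehyde without isomerisation to the allenyl aldehyde.

Step 2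
Reactants: 2 pent-3-ynal; 3 cis-but-2-ene
Product: 4 (3S,4S)-3-methyloct-1-en-6-yn-4-ol
Conditions: 3, KOtBu, n-BuLi, THF, −78 to −45 °C; (+)-B-methoxydiisopinocampheylborane, then BF3·OEt2, −78 °C; 2, −78 °C; NaOH, H2O2
Reagents that add atoms: cis-but-2-ene (3), C/C=C\C
Why: Brown crotylboration through a chair Zimmerman–Traxler transition state: the (Z)-crotyl geometry should give the syn adduct, and the isopinocampheyl groups derived from (−)-α-pinene should direct attack to the Re face of the aldehyde, setting 3S,4S.

Step 3
Reactants: 4 (3S,4S)-3-methyloct-1-en-6-yn-4-ol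
Product: 5 (1S,2S,4E)-4-ethylidene-2-methyl-3-methylidenecyclopentan-1-ol
Conditions: Pd(OAc)2 (5 mol %), PPh3 (10 mol %), toluene, 60 °C
Reagents that add atoms: none
Why: Palladium-catalysed 1,6-enyne cycloisomerisation (Alder-ene type, 5-exo ring closure): the only β-hydrogen of the primary alkylpalladium intermediate is the ring C–H, so the 1,3-diene should result, and syn addition across the alkyne fixes the (E)-ethylidene; the two stereocenters are untouched.

Step 4
Reactants: 5 (1S,2S,4E)-4-ethylidene-2-methyl-3-methylidenecyclopentan-1-ol; 6 diketene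
Product: 8 (1S,2S,4E)-4-ethylidene-2-methyl-3-methylidenecyclopentyl 2-diazo-3-oxobutanoate, via acetoacetate ester 7 (not isolated)
Conditions: 6, DMAP (cat.), THF, 0 °C; then 4-acetamidobenzenesulfonyl azide, Et3N, MeCN, 0 to 23 °C
Reagents that add atoms: diketene (6), C=C1CC(=O)O1; 4-acetamidobenzenesulfonyl azide, CC(=O)Nc1ccc(cc1)S(=O)(=O)N=[N+]=[N-]
Why: Acetoacetylation of the secondary alcohol by diketene (retention, no C–O cleavage) followed by Regitz diazo transfer to the active methylene group.

Step 5
Reactants: 8 (1S,2S,4E)-4-ethylidene-2-methyl-3-methylidenecyclopentyl 2-diazo-3-oxobutanoate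
Product: 9 (1S,2S,4E)-4-ethylidene-2-methyl-3-methylidenecyclopentyl 3-[(tert-butyldimethylsilyl)oxy]-2-diazobut-3-enoate
Conditions: TBSOTf, Et3N, CH2Cl2, 0 °C
Reagents that add atoms: tert-butyldimethylsilyl triflate, CC(C)(C)[Si](C)(C)OS(=O)(=O)C(F)(F)F
Why: O-silylation of the diazo β-keto ester (enolisation toward the methyl group) gives the siloxyvinyl diazoacetate, the standard precursor of a donor/acceptor vinylcarbenoid.

Step 6
Reactants: 9 (1S,2S,4E)-4-ethylidene-2-methyl-3-methylidenecyclopentyl 3-[(tert-butyldimethylsilyl)oxy]-2-diazobut-3-enoate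
Product: 11 (3S,4S,10S) tricyclic lactone (hydroazulene with C1=C5 and C7=C8 double bonds, OTBS on C8, methyls on C4 and C10, C7 carboxyl lactonised onto the C3 oxygen), via cyclopropane lactone 10 (not isolated)
Conditions: Rh2(O2CC7H15)4 (dirhodium tetraoctanoate, 1 mol %), toluene (0.01 M), syringe-pump addition of 9 at 23 °C; then 90 °C
Reagents that add atoms: none
Why: Proposed new method: dirhodium-induced loss of N2 from 9 gives a siloxyvinyl carbenoid that the ester tether can deliver only to the diene face syn to the C3 oxygen; it cyclopropanates the terminal C5=C6 methylene (C7–C6 and C7–C5 formed, a six-membered lactone fused to the new three-membered ring) to give 10, in which the tether forces the lactone carbonyl cis to C4 and hence the siloxyvinyl group cis to the ethylidene-bearing C1, i.e. a cis-divinylcyclopropane. This should undergo a boat-type [3,3] (Cope) shift that breaks C5–C7 and forms C9–C10, closing the seven-membered carbocycle and widening the lactone to a seven-membered bridge. The closest known reaction type is the intramolecular tandem cyclopropanation/Cope rearrangement (formal [4+3]) of dienyl vinyldiazoacetates; new here are the homoallylic, ring-borne tether and the bridgehead C1=C5 alkene it leaves in 11 (a bicyclo[4.2.1]non-1(8)-ene unit, strained but of an isolable class), which is why the Cope stage is driven thermally. C10, the only new stereocenter that survives, is set by suprafacial addition of the three-carbon unit on the face fixed by the (S)-carbinol carbon C3 together with the (E)-ethylidene geometry (methyl outside in the boat), which should give 10S with the methyl cis to the C7 carboxyl carbon. The step needs methylene-over-ethylidene site selectivity and cyclopropanation over allylic C–H insertion; the less substituted, more nucleophilic diene terminus, the trans C4 methyl (pointing away from the tether) and slow addition to a carboxylate catalyst of moderate electrophilicity should secure both.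

Step 7
Reactants: 11 (3S,4S,10S) tricyclic silyl enol ether lactone
Product: 13 (3S,4S,7S,8R,10S) tricyclic 8-hydroxy lactone, via keto lactone 12 (not isolated)
Conditions: TBAF, AcOH (1:1), THF, −20 °C; then MeOH, NaBH4, −40 °C
Reagents that add atoms: none
Why: Fluoride cleaves the silyl enol ether of the β-keto lactone, and protonation at C7 can only give the epimer whose carboxyl carbon stays bridged to the C3 oxygen (7S); NaBH4 should then attack the C8 ketone anti to the pseudo-axial C7–carboxyl bond, away from the lactone bridge, giving the 8R alcohol cis to the bridge, the ketone being reduced much faster than the lactone.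

Step 8
Reactants: 13 (3S,4S,7S,8R,10S) tricyclic 8-hydroxy lactone
Product: 14 (3S,4S,7S,8R,10S)-guai-1(5)-ene-3,8,11-triol
Conditions: MeMgBr (5 equiv), THF, −40 to 0 °C
Reagents that add atoms: methylmagnesium bromide, C[Mg]Br
Why: Double Grignard addition to the lactone builds the C11 tertiary carbinol and releases the C3 hydroxyl, relieving the bridgehead-alkene strain; the C8 magnesium alkoxide formed first guards against retro-aldol cleavage.

Step 9
Reactants: 14 (3S,4S,7S,8R,10S)-guai-1(5)-ene-3,8,11-triol
Product: 15 8,11-O-isopropylidene acetal of 14 (C3 hydroxyl free)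
Conditions: 2,2-dimethoxypropane, pyridinium p-toluenesulfonate (cat.), CH2Cl2, 23 °C
Reagents that add atoms: 2,2-dimethoxypropane, COC(C)(C)OC
Why: Thermodynamic acetonide formation engages only the 1,3-diol (six-membered dioxane) and leaves the isolated C3 hydroxyl free.

Step 10
Reactants: 15 8,11-O-isopropylidene acetal of 14
Product: 16 (4S,7S,8R,10S)-8,11-(isopropylidenedioxy)guai-1(5)-en-3-one
Conditions: Dess–Martin periodinane, NaHCO3, CH2Cl2, 0 °C
Reagents that add atoms: none
Why: Dess–Martin oxidation of the only free secondary alcohol under buffered conditions; the β,γ-unsaturated ketone is taken on crude.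

Step 11
Reactants: 16 (4S,7S,8R,10S)-8,11-(isopropylidenedioxy)guai-1(5)-en-3-one
Product: 18 (1R,7S,8R,10S)-8,11-dihydroxyguai-4-en-3-one, via enone acetonide 17 (not isolated)
Conditions: 2 M aq. HCl, THF, 23 to 40 °C
Reagents that add atoms: none
Why: Acid-catalysed enolisation should move the double bond into conjugation at the more substituted C4=C5 position (tetrasubstituted enone) and set C1 under thermodynamic control by γ-protonation of the dienol (C2 branch trans to the C10 methyl, 1R), while the acetonide is hydrolysed.

Step 12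
Reactants: 18 (1R,7S,8R,10S)-8,11-dihydroxyguai-4-en-3-one; 19 angelic acid
Product: 20 (1R,7S,8R,10S)-8-angeloyloxy-11-hydroxyguai-4-en-3-one
Conditions: 19, 2,4,6-trichlorobenzoyl chloride, Et3N, toluene, 23 °C; then 18, 75 °C
Reagents that add atoms: angelic acid (19), C/C=C(/C)C(=O)O
Why: Yamaguchi esterification through the preformed mixed anhydride, without a nucleophilic catalyst, should acylate the secondary C8 hydroxyl in preference to the tertiary one and keep the (Z)-geometry of the angeloyl group.

Step 13
Reactants: 20 (1R,7S,8R,10S)-8-angeloyloxy-11-hydroxyguai-4-en-3-one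
Product: 21 torilin
Conditions: Ac2O, Sc(OTf)3 (5 mol %), MeCN, −20 °C
Reagents that add atoms: acetic anhydride, CC(=O)OC(C)=O
Why: Lewis-acid-catalysed acetylation is the standard way to acylate a hindered tertiary alcohol, and the low temperature should spare the angelate and the enone.

## Compound list

1 | pent-3-yn-1-ol | CC#CCCO | starting material
2 | pent-3-ynal | CC#CCC=O | intermediate
3 | cis-but-2-ene | C/C=C\C | starting material
4 | (3S,4S)-3-methyloct-1-en-6-yn-4-ol | C=C[C@H](C)[C@@H](O)CC#CC | intermediate
5 | (1S,2S,4E)-4-ethylidene-2-methyl-3-methylidenecyclopentan-1-ol | C=C1[C@H](C)[C@@H](O)C/C1=C\C | intermediate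
6 | diketene (4-methylideneoxetan-2-one) | C=C1CC(=O)O1 | starting material
7 | (1S,2S,4E)-4-ethylidene-2-methyl-3-methylidenecyclopentyl 3-oxobutanoate | C=C1[C@H](C)[C@@H](OC(=O)CC(C)=O)C/C1=C\C | intermediate
8 | (1S,2S,4E)-4-ethylidene-2-methyl-3-methylidenecyclopentyl 2-diazo-3-oxobutanoate | C=C1[C@H](C)[C@@H](OC(=O)C(=[N+]=[N-])C(C)=O)C/C1=C\C | intermediate
9 | (1S,2S,4E)-4-ethylidene-2-methyl-3-methylidenecyclopentyl 3-[(tert-butyldimethylsilyl)oxy]-2-diazobut-3-enoate | C=C1[C@H](C)[C@@H](OC(=O)C(=[N+]=[N-])C(=C)O[Si](C)(C)C(C)(C)C)C/C1=C\C | intermediate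
10 | cyclopropane lactone: six-membered lactone C3–O–CO–C7–C5–C4 bridging the cyclopentane, C5–C6–C7 cyclopropane on the face of the lactone oxygen, 1-(TBS-oxy)vinyl on C7 cis to C1, (E)-ethylidene on C1, C4 methyl anti to the lactone bridge | C/C=C1\C[C@@H]2OC(=O)[C@@]3(C(=C)O[Si](C)(C)C(C)(C)C)C[C@]13[C@@H]2C | intermediate
11 | (3S,4S,10S) tricyclic silyl enol ether lactone: hydroazulene with C1=C5 and C7=C8 double bonds, OTBS on C8, methyls on C4 and C10, C7 carboxyl lactonised onto the C3 oxygen | C[C@H]1CC(O[Si](C)(C)C(C)(C)C)=C2CC3=C1C[C@H](OC2=O)[C@H]3C | intermediate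
12 | (3S,4S,7S,10S) tricyclic 8-oxo lactone | C[C@H]1CC(=O)[C@@H]2CC3=C1C[C@H](OC2=O)[C@H]3C | intermediate
13 | (3S,4S,7S,8R,10S) tricyclic 8-hydroxy lactone | C[C@H]1C[C@@H](O)[C@@H]2CC3=C1C[C@H](OC2=O)[C@H]3C | intermediate
14 | (3S,4S,7S,8R,10S)-guai-1(5)-ene-3,8,11-triol | C[C@H]1C[C@@H](O)[C@@H](C(C)(C)O)CC2=C1C[C@H](O)[C@H]2C | intermediate
15 | (3S,4S,7S,8R,10S)-8,11-(isopropylidenedioxy)guai-1(5)-en-3-ol | C[C@H]1C[C@H]2OC(C)(C)OC(C)(C)[C@H]2CC3=C1C[C@H](O)[C@H]3C | intermediate
16 | (4S,7S,8R,10S)-8,11-(isopropylidenedioxy)guai-1(5)-en-3-one | C[C@H]1C[C@H]2OC(C)(C)OC(C)(C)[C@H]2CC3=C1CC(=O)[C@H]3C | intermediate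
17 | (1R,7S,8R,10S)-8,11-(isopropylidenedioxy)guai-4-en-3-one | CC1(C)O[C@@H]2C[C@H](C)[C@H]3CC(=O)C(C)=C3C[C@@H]2C(C)(C)O1 | intermediate
18 | (1R,7S,8R,10S)-8,11-dihydroxyguai-4-en-3-one | O[C@@H]1C[C@H](C)[C@H]2CC(=O)C(C)=C2C[C@@H]1C(C)(C)O | intermediate
19 | angelic acid ((Z)-2-methylbut-2-enoic acid) | C/C=C(/C)C(=O)O | starting material
20 | (1R,7S,8R,10S)-8-angeloyloxy-11-hydroxyguai-4-en-3-one | C/C=C(/C)C(=O)O[C@@H]1C[C@H](C)[C@H]2CC(=O)C(C)=C2C[C@@H]1C(C)(C)O | intermediate
21 | torilin, (1R,7S,8R,10S)-11-acetoxy-8-angeloyloxyguai-4-en-3-one | C/C=C(/C)C(=O)O[C@@H]1C[C@H](C)[C@H]2CC(=O)C(C)=C2C[C@@H]1C(C)(C)OC(C)=O | target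

## Step count and risks

Total step count: 13. Longest linear sequence: 13 steps (from pent-3-yn-1-ol 1).

Steps most likely to fail:

1. Step 6 (the step that bears the label). The carbenoid may be diverted into intramolecular allylic C–H insertion or into cyclopropanation at the ethylidene terminus, and the Cope stage may stall or reverse because of the strain of the bridgehead alkene. The fallback sets out from dienol 5 and comes back at triol 14, using the intermolecular version of the same annulation, which is known chemistry. Dienol 5 would be silylated (TBSCl, imidazole) to its TBS ether F1 and combined with methyl 3-[(tert-butyldimethylsilyl)oxy]-2-diazobut-3-enoate F2 (from methyl acetoacetate by diazo transfer and silylation) under Rh2(O2CC7H15)4 in hexane. The three-carbon unit should add anti to the C4 methyl group next to the reacting methylene, giving the bicyclic silyl enol ether ester F3. Buffered fluoride at low temperature would free the β-keto ester F4. Noyori–Ikariya transfer hydrogenation with dynamic kinetic resolution (RuCl(TsDPEN)(p-cymene), the enantiomer matched to the 8R alcohol, HCO2H/Et3N) should give the cis-hydroxy ester F5. MeMgBr would convert it into the diol silyl ether F6, and TBAF would give 14.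

2. Step 11. Equilibration may settle on the wrong C1 epimer, or the double bond may migrate toward C1=C2 instead of C4=C5. The fallback sets out from acetonide 15 and comes back at enone acetonide 17; it sets C1 kinetically. Hydroxyl-directed hydrogenation of the C1=C5 alkene with [Ir(cod)(PCy3)(py)]PF6 and H2 in CH2Cl2 should deliver both hydrogens from the face of the C3 hydroxyl, giving the saturated cis-fused alcohol F7 with the required C1–H. Dess–Martin oxidation would give ketone F8, and TMSCl, Et3N, DMF at 80 °C the more substituted trimethylsilyl enol ether F9. Saegusa–Ito oxidation with Pd(OAc)2 in MeCN should then give 17, which would be deprotected with pyridinium p-toluenesulfonate in methanol, conditions too mild for γ-enolisation, to reach 18.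

3. Step 12. The angeloyl unit may isomerise from Z to E (tiglate formation) during activation, or acylation of the hindered secondary alcohol may be too slow. The fallback sets out from diol enone 18 and comes back at angelate 20, building the Z-alkene after acylation. Diol 18 would be coupled (N,N'-dicyclohexylcarbodiimide, DMAP) with 2-[bis(2,2,2-trifluoroethoxy)phosphoryl]propanoic acid to the phosphonate ester F10. Still–Gennari olefination (KN(SiMe3)2, 18-crown-6, THF, −78 °C, then acetaldehyde) should then give the (Z)-2-methylbut-2-enoate 20.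

## Further compounds

F1 | step 6 | tert-butyl{[(1S,2S,4E)-4-ethylidene-2-methyl-3-methylidenecyclopentyl]oxy}dimethylsilane | C=C1[C@H](C)[C@@H](O[Si](C)(C)C(C)(C)C)C/C1=C\C
F2 | step 6 | methyl 3-[(tert-butyldimethylsilyl)oxy]-2-diazobut-3-enoate | COC(=O)C(=[N+]=[N-])C(=C)O[Si](C)(C)C(C)(C)C
F3 | step 6 | (3S,4S,10S) methyl 3,8-bis[(tert-butyldimethylsilyl)oxy]guaia-1(5),7-diene-11-oate analogue (C7 methyl ester, C7=C8 silyl enol ether) | COC(=O)C1=C(O[Si](C)(C)C(C)(C)C)C[C@H](C)C2=C(C1)[C@H](C)[C@@H](O[Si](C)(C)C(C)(C)C)C2
F4 | step 6 | (3S,4S,10S) β-keto ester (C8 ketone, C7 methyl ester, C7 epimers and enol in equilibrium, C3 OTBS) | COC(=O)C1C(=O)C[C@H](C)C2=C(C1)[C@H](C)[C@@H](O[Si](C)(C)C(C)(C)C)C2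
F5 | step 6 | (3S,4S,7S,8R,10S) cis-hydroxy ester (C8 hydroxyl, C7 methyl ester, C3 OTBS) | COC(=O)[C@@H]1[C@H](O)C[C@H](C)C2=C(C1)[C@H](C)[C@@H](O[Si](C)(C)C(C)(C)C)C2
F6 | step 6 | (3S,4S,7S,8R,10S)-3-[(tert-butyldimethylsilyl)oxy]guai-1(5)-ene-8,11-diol | CC(C)(O)[C@@H]1[C@H](O)C[C@H](C)C2=C(C1)[C@H](C)[C@@H](O[Si](C)(C)C(C)(C)C)C2
F7 | step 11 | 8,11-(isopropylidenedioxy)guaian-3-ol, cis-fused, with H-1 and H-5 on the face of the C3 hydroxyl | C[C@H]1C[C@H]2OC(C)(C)OC(C)(C)[C@H]2C[C@H]3[C@@H]1C[C@H](O)[C@H]3C
F8 | step 11 | 8,11-(isopropylidenedioxy)guaian-3-one, cis-fused | C[C@H]1C[C@H]2OC(C)(C)OC(C)(C)[C@H]2C[C@H]3[C@@H]1CC(=O)[C@H]3C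
F9 | step 11 | 8,11-(isopropylidenedioxy)-3-[(trimethylsilyl)oxy]guai-3-ene | C[C@H]1C[C@H]2OC(C)(C)OC(C)(C)[C@H]2C[C@H]3[C@@H]1CC(O[Si](C)(C)C)=C3C
F10 | step 12 | 8-O-{2-[bis(2,2,2-trifluoroethoxy)phosphoryl]propanoyl} derivative of 18 | CC(C(=O)O[C@@H]1C[C@H](C)[C@H]2CC(=O)C(C)=C2C[C@@H]1C(C)(C)O)P(=O)(OCC(F)(F)F)OCC(F)(F)F
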